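## Structural features

The target is a cyclised, chlorinated prostanoid in which ring A, a 2-chlorocyclopent-2-en-1-one (C8, C9 ketone, C10–Cl, C11=, C12), is cis-fused through the C8–C12 bond to ring B, a tetrahydrofuran (C12–O–C6–C7–C8). C12 is a fully substituted, oxygen-bearing fusion carbon that also carries the (Z)-oct-2-enyl chain C13–C20; C6 carries the side chain C5(OAc)–C4–C1 ending in the methyl ester, and C7 carries the second acetate. Five stereocentres are contiguous (C5, C6, C7, C8, C12): on ring B, C13, the C7 acetoxy group and C5 lie on one face (β below), while C11 and C9, that is ring A, lie on the other (α). The fragile points are: the C7 acetate, which is β to the C9 ketone and leaves by E1cB once C8 is enolised; the α-chloroenone; the skipped (Z)-alkene, the most nucleophilic π bond, which excludes free halogen or peracid late in the route; and the C5 oxygen, which as a free hydroxyl or alkoxide can close onto the C1 ester (δ-lactone). The real difficulty is the quaternary ether carbon C12 in a fixed relation to C6 and in one absolute sense, followed by a ring-A closure on the α face that leaves the C7 oxygen on the β face. The key step uses the fact that C12 and C6 flank the ring-B oxygen and hold C13 and C5 cis: they are the two bridgeheads of an 8-oxabicyclo[3.2.1]oct-6-en-3-one whose three-carbon bridge is C13–C14–C5 (C14 the ketone) and whose etheno bridge is C7=C8. A furan–oxyallyl (4+3) cycloaddition therefore makes C12–C13 and C5–C6 together, and oxygen insertion into C5–C14 later releases both chains.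

## Logic of the disconnections

**22 ⇒ 20.** The C10=C11 double bond and the acetyl groups on the C7 and C11 oxygens are removed (retro-E1cB, retro-acylation). The β-acetoxy enone is the most base-sensitive array, so it is made last. The gain is a saturated chloro ketone with two free hydroxyls. The forward step must start its elimination at C10–H (α to carbonyl and chlorine) and not at C8–H, which would expel the C7 acetate.

**20 ⇒ 19 ⇒ 18 ⇒ 17.** The C10–Cl bond and two silyl ethers are cut. Chlorine has to arrive as an electrophile on an enolate, because the (Z)-alkene forbids free halogen. The gain is a halogen-free β-hydroxy ketone. The forward enolisation must take the C10 methylene, not the C8 methine, and must meet only poor leaving groups at C7 and C11; hence both oxygens are silylated in 18.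

**17 ⇒ 15.** Ring A is opened at C8–C9; the C9 carbonyl goes back to a nitrile and the C7 hydroxyl to a C7–C8 epoxide. The C8–C9 bond and the C7 oxygen are trans on ring B, which is the signature of an epoxide opened with C–C bond formation. A nitrile is already at the ketone oxidation level, and single-electron chemistry tolerates the esters. The gain is a monocyclic precursor with C7 and C8 traced to one epoxide. The demands are an epoxide on the β face, cleavage of its C8–O bond, and radical addition to the nitrile faster than reduction.

**15 ⇒ 14 ⇒ 13.** The C5–OAc bond is cut with inversion and the epoxide oxygen is removed. The C5 hydroxyl, which emerges with the wrong configuration, first serves as the directing group for the epoxidation (either epimer directs to the β face) and is then inverted and acetylated in one operation. The forward steps need oxygen delivery that beats the more electron-rich (Z)-alkene, an SN2 reaction at a hindered α-alkoxy carbinol, and a 5-hydroxy ester that does not lactonise.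

**13 ⇒ 11 + 12.** The C14=C15 bond is cut. The gain is removal of the C15–C20 chain as a commercial salt; the C14 aldehyde appears masked with the C5 oxygen. The demands are Z-selectivity and an ylide free of excess base.

**11 ⇒ 10 ⇒ 9.** C14 is returned to the lactone level and the C5–O bond is traced to the C5–C14 bond of a ketone. This turns the two chains back into one ring, so the acyclic C5 carbinol becomes a ring stereocentre under thermodynamic control. The forward oxidation must migrate C5, not C13, and spare the C7=C8 bond; the hydride must stop at the lactol and spare ester and nitrile.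

**9 ⇒ 8 ⇒ 2 + 5.** C12–C13 and C5–C6 are cut, the two C–C bonds at the carbons flanking the ring-B oxygen. The whole framework reduces to a 2-substituted furan and an α,α′-dibromoketone, with three stereocentres formed. The demands are regiochemistry (CH2 terminus to the substituted furan carbon) and selection of one furan face.
- For face selection the arm of 2 carries a C11 carbinol, which steers the cycloaddition and later becomes the leaving group that gives C10=C11.
- C9 is a nitrile, so no deprotection, oxidation or carbonyl umpolung is needed later.
- The spatial arrangements of 8 at C12 and C6 agree with those of 22; its equatorial C5 centre is the epimer that requires the inversion of step 10.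

**2 ⇒ 1; 5 ⇒ 4 ⇒ 3.** The C11–H bond comes from enantioselective reduction of a commercial β-keto nitrile; the two C–Br bonds and the ester come from a commercial keto acid.

## Other disconnections considered

**Alternative 1:** The cut is C9–C10 in ring A, with C10–Cl traced to C10–Si. In the forward step the 4-alkynal A2 (C9 aldehyde on C8, silylethynyl group on C12) is treated with [Rh(dppe)]2(BF4)2 (monovalent rhodium); insertion into the aldehyde C–H, trans addition across the alkyne and reductive elimination give the 2-silylcyclopentenone A1. Chlorine would then replace silicon.
- In favour: ring A and its enone arise in one catalytic, base-free step, and C10 is marked for halogenation from the outset.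
- Against: A2 is a β-acetoxy aldehyde with an enolisable C8, open to loss of the C7 acetate, epimerisation and decarbonylation. Its ring B, with four contiguous centres and the quaternary propargylic ether C12, must be built without a rigid template. Silicon-to-chlorine exchange on an electron-poor vinylsilane needs electrophilic chlorine, which the (Z)-alkene does not tolerate.
- Comparison: structurally it leaves the hardest element (C12 and C6) to other chemistry. Mechanistically its ring-A closure is better than the chosen plan, because it has no regiochemical ambiguity whereas the epoxide opening of step 11 has two possible senses. In step economy the closure itself is equal, but the path to A2 is expected to be longer than the nine steps that lead to 15.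

**Alternative 2:** The cut is C6–C7 in ring B. In the forward step A4 (ring A complete, C7 aldehyde on C8, (Z)-γ-alkoxyallylstannane tethered through the C12 oxygen) cyclises thermally or with BF3·OEt2. The oxygen-bearing allyl terminus C6 adds to the aldehyde to give A3, with the C7 hydroxyl and the C6 vinyl group cis.
- In favour: C6 and C7 are set together in a closed transition state. Ring A and its chlorine come from a cyclopentenone building block, so no late chlorination is needed; on this point it is better than the chosen plan.
- Against: the stannane has to be built on a hindered tertiary C12 alkoxide (allylation, then metalation and stannylation with strong base next to a chloroalkene). A3 lacks the C5 stereocentre and the whole C1–C4 chain, so the vinyl group must be oxidised and extended under new stereocontrol. C9 still needs oxidation, and stoichiometric tin is used.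
- Comparison: structurally it fixes two of five centres and leaves C5 open. Mechanistically this cyclisation is well behaved for six- and seven-membered ethers but less established for a tetrahydrofuran fused to a cyclopentene. In step economy it is worse, since the chosen plan carries C5 and its chain from 5.

**Alternative 3:** The cut is C8–C12. In the forward step the diazo keto ester A6 with Rh2(OAc)4 forms a carbenoid at C8 that inserts into the ether-activated C12–H bond with retention, giving the tetrahydrofuran-3-one A5.
- In favour: quaternary C12 comes from a secondary carbinol of known configuration, and C5/C6 from a separate chiral fragment joined by ether formation. Absolute configuration then needs no facial-selectivity argument; on this point it is better than the chosen plan. Five-membered C–H insertion next to oxygen is a dependable mode.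
- Against: A5 has no ring A (C10 is absent, C11 is a protected hydroxymethyl group, C9 an ester). C7 is a ketone that must be reduced to the β-alcohol from the more hindered side, and C8 stays epimerisable. The carbenoid can also attack the (Z)-alkene or benzylic C–H bonds.
- Comparison: structurally it solves C12 but not the ring fusion. Mechanistically the precedent is equal to that of the chosen key step. In step economy it is clearly longer after the key step.

Key step: step 4

Assumption (chemistry): in step 4 the zinc alkoxide at C11 is taken to deliver the oxyallyl to the furan face on which the C11 oxygen lies when the carbinol C–H eclipses the furan C12=C8 bond. This maps the (S)-carbinol 2 onto the target series; the enantiomeric transfer-hydrogenation catalyst would supply the (R)-carbinol should the sense prove opposite.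

## Route

Step 1
Reactants: 1 3-(furan-2-yl)-3-oxopropanenitrile
Product: 2 (S)-3-(furan-2-yl)-3-hydroxypropanenitrile
Conditions: RuCl(p-cymene)[(S,S)-TsDPEN] (1 mol%), HCO2H–Et3N (5:2), rt
Reagents that add atoms: none
Why: Asymmetric transfer hydrogenation of an aryl β-keto nitrile; the (S,S)-catalyst should deliver hydride to the face that gives the (S)-carbinol, as with other aryl ketones, and this sets C11.

Step 2
Reactants: 3 6-oxoheptanoic acid
Product: 4 methyl 6-oxoheptanoate
Conditions: MeOH, H2SO4 (cat.), reflux
Reagents that add atoms: methanol CO
Why: Fischer esterification; the methyl ester is the C1 group of the target and keeps an acidic proton away from the organozinc of step 4.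

Step 3
Reactants: 4 methyl 6-oxoheptanoate
Product: 5 methyl 5,7-dibromo-6-oxoheptanoate (racemic)
Conditions: Br2 (2.0 equiv), HBr (33% in AcOH, cat.), CH2Cl2, 0 °C → rt
Reagents that add atoms: bromine BrBr
Why: Acid-catalysed α-bromination of a ketone through its enols; the first bromine enters at the more substituted C5, the second at the methyl group because an α-bromine retards enolisation toward its own carbon, and HBr equilibrates positional isomers toward the α,α′-dibromide.

Step 4
Reactants: 2 (S)-3-(furan-2-yl)-3-hydroxypropanenitrile; 5 methyl 5,7-dibromo-6-oxoheptanoate
Product: 8 hydroxy ketone cycloadduct (8-oxabicyclo[3.2.1]oct-6-en-3-one; C5 chain equatorial; free C11 hydroxyl), via ethylzinc oxyallyl cation 6 (not isolated), via C5-axial cycloadduct 7 (not isolated)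
Conditions: Et2Zn (2.2 equiv), toluene, 0 °C; 5 (1.6 equiv) added over 2 h, 0 °C → rt; aq. NH4Cl; then DBU (0.2 equiv), CH2Cl2, rt
Reagents that add atoms: none
Why: Et2Zn converts 2 into its ethylzinc alkoxide and, by bromine–zinc exchange on 5 followed by loss of bromide, generates the zinc-bound oxyallyl cation 6. Cation 6 adds across the 2- and 5-positions of the furan in a (4+3) cycloaddition, either concerted but asynchronous or stepwise (attack of the free furan α-carbon C6 on the substituted terminus C5, then enolate closure at C12); the closest known reaction is the cycloaddition of furans with oxyallyl cations from α,α′-dibromoketones, including its hydroxyl-directed variant with secondary furyl carbinols. The seven-membered carbocycle C12–C13–C14–C5–C6–C7–C8 is closed by this annulation with both new σ bonds on one furan face, so the furan oxygen becomes the one-atom bridge. C12 and C6 are cis by necessity of the bridge, and their absolute sense is controlled by the C11 stereocentre, whose zinc alkoxide binds the oxyallyl oxygen and guides it to the face on which the C11 oxygen lies. Because C11 is fixed, the two ring-enantiomeric series are diastereomers, so any minor one is removed by chromatography. C5 forms as a mixture, and DBU converts the axial epimer 7 through the enol into the equatorial epimer 8 (thermodynamic control). The regiochemistry (CH2 terminus to the substituted furan carbon) is secured by sterics at the forming quaternary centre and by pairing of the more nucleophilic free furan α-carbon with the cation-stabilising substituted terminus. Ester and nitrile are inert to the organozinc.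

Step 5
Reactants: 8 hydroxy ketone cycloadduct
Product: 9 C11 tert-butyldimethylsilyl ether of 8
Conditions: t-BuMe2SiOTf (1.2 equiv), 2,6-lutidine, CH2Cl2, −78 → 0 °C
Reagents that add atoms: tert-butyldimethylsilyl trifluoromethanesulfonate CC(C)(C)[Si](C)(C)OS(=O)(=O)C(F)(F)F
Why: Silylation of a hindered secondary alcohol with a silyl triflate; it removes the hydroxyl that would later direct epoxidation to the α face and installs an ether that lasts to step 14, and at low temperature the alcohol reacts far faster than the ketone enolises.

Step 6
Reactants: 9 C11 silyl ether ketone
Product: 10 bridged lactone (3,9-dioxabicyclo[4.2.1]non-7-en-4-one; oxygen between C14 and C5)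
Conditions: Me3SiOOSiMe3 (2 equiv), Me3SiOTf (0.2 equiv), CH2Cl2, −40 → −20 °C
Reagents that add atoms: bis(trimethylsilyl) peroxide C[Si](C)(C)OO[Si](C)(C)C
Why: Baeyer–Villiger oxidation with a silyl peroxide and a Lewis acid; the more substituted C5 migrates from C14 to oxygen with retention, and this oxidant does not epoxidise the C7=C8 bond as a peracid could.

Step 7
Reactants: 10 bridged lactone
Product: 11 lactol (C14 hemiacetal; both anomers)
Conditions: i-Bu2AlH (1.05 equiv), toluene, −78 °C; MeOH, then aq. KNaC4H4O6
Reagents that add atoms: none
Why: Partial reduction of a lactone to a lactol; the bridged lactone (E-ester geometry) is more electrophilic than the acyclic methyl ester and the nitrile, and its tetrahedral aluminate is stable at −78 °C, so one equivalent of hydride should stop at the lactol.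

Step 8
Reactants: 11 lactol; 12 hexyltriphenylphosphonium bromide
Product: 13 hydroxy ester with the (Z)-oct-2-enyl chain on C12 (2,5-dihydrofuran; free C5 hydroxyl not yet inverted)
Conditions: 12 (2.5 equiv), NaN(SiMe3)2 (2.4 equiv), THF, −78 → 0 °C; 11 added at −78 °C, then → −10 °C; AcOH (3 equiv) at −40 °C
Reagents that add atoms: none
Why: Wittig olefination of the open hydroxy aldehyde form of the lactol with an unstabilised ylide under salt-free conditions should give the (Z)-alkene; a slight deficit of base leaves no amide to deprotonate next to the nitrile, and the cold acidic quench protonates the C5 alkoxide before it adds to the C1 ester.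

Step 9
Reactants: 13 hydroxy ester
Product: 14 β-epoxide at C7–C8 (epoxide oxygen cis to C5 and C13)
Conditions: VO(acac)2 (8 mol%), t-BuOOH (1.5 equiv, in decane), CH2Cl2, 0 °C → rt
Reagents that add atoms: tert-butyl hydroperoxide CC(C)(C)OO
Why: Hydroxyl-directed epoxidation of a homoallylic alcohol; the vanadate ester of the C5 hydroxyl delivers oxygen to the ring-B face that carries C5 (β), which places the C7 oxygen as in the target, and the unbound (Z)-alkene is not epoxidised.

Step 10
Reactants: 14 epoxy alcohol
Product: 15 epoxy acetate with C5 inverted to the configuration of the target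
Conditions: PPh3, DIAD, AcOH, toluene, 0 °C → rt
Reagents that add atoms: acetic acid CC(=O)O
Why: Mitsunobu reaction; SN2 displacement of the activated C5 oxygen by acetate inverts C5 and installs the C5 acetate in the same operation.

Step 11
Reactants: 15 epoxy acetate nitrile
Product: 17 hydroxy ketone (ring A cyclopentanone cis-fused to ring B; C7 hydroxyl β), via cyclic ketimine 16 (not isolated)
Conditions: Cp2TiCl2 (2.6 equiv), Zn dust, THF, rt (gives Cp2TiCl, added slowly to 15 in THF); then 1 M aq. HCl, 0 °C
Reagents that add atoms: water O
Why: Cp2TiCl-mediated reductive epoxide opening (trivalent titanium, single-electron transfer) with radical cyclisation onto a nitrile; the C8 radical closes 5-exo on C9 from the α face, the only face the C12 tether reaches, so ring A is cis-fused and the C7 oxygen stays β. The iminyl radical is reduced by a second Cp2TiCl and ketimine 16 is hydrolysed on work-up, while the esters and acetate are untouched.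

Step 12
Reactants: 17 hydroxy ketone
Product: 18 C7 triethylsilyl ether of 17
Conditions: Et3SiOTf (1.2 equiv), 2,6-lutidine, CH2Cl2, −78 °C
Reagents that add atoms: triethylsilyl trifluoromethanesulfonate CC[Si](CC)(CC)OS(=O)(=O)C(F)(F)F
Why: Silylation of a β-hydroxy ketone with a silyl triflate; the C7 oxygen becomes a poor leaving group and no free hydroxyl remains for retro-aldol cleavage in the enolate step.

Step 13
Reactants: 18 bis-silyl ketone
Product: 19 C10-chloro ketone (C10 epimers)
Conditions: LiN(SiMe3)2 (1.1 equiv), THF, −78 °C; NCS (1.2 equiv), −78 → −40 °C; aq. NH4Cl
Reagents that add atoms: N-chlorosuccinimide O=C1CCC(=O)N1Cl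
Why: Kinetic enolate formation and electrophilic α-chlorination; the bulky amide takes a proton from the C10 methylene and not from the hindered C8 methine, and the ketone is several pKa units more acidic than the ester and acetate. Silyloxy groups β to the enolate are not expelled at −78 °C, and NCS leaves the (Z)-alkene alone.

Step 14
Reactants: 19 C10-chloro bis-silyl ketone
Product: 20 chloro diol ketone (free C7 and C11 hydroxyls)
Conditions: HF·pyridine, pyridine, THF, 0 °C → rt
Reagents that add atoms: none
Why: Fluoride-mediated cleavage of both silyl ethers under buffered conditions that the acetate, ester and α-chloro ketone tolerate; any early loss of water at C11 only anticipates step 15.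

Step 15
Reactants: 20 chloro diol ketone
Product: 22 CNP0318775.1 (target), via triacetate 21 (not isolated)
Conditions: Ac2O (6 equiv), pyridine, DMAP (0.1 equiv), CH2Cl2, 0 °C → rt; then Et3N (1.2 equiv), 0 °C
Reagents that add atoms: acetic anhydride CC(=O)OC(C)=O
Why: Acetylation of both hydroxyls followed by E1cB elimination; in 21 the C10 proton (α to carbonyl and chlorine) is far more acidic than the C8 proton, so the amine expels the C11 acetate to give the chloroenone while the C7 and C5 acetates stay.

## Compound list

1 | 3-(furan-2-yl)-3-oxopropanenitrile | N#CCC(=O)c1ccco1 | starting material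
2 | (S)-3-(furan-2-yl)-3-hydroxypropanenitrile (C11 carbinol, C9 nitrile) | N#CC[C@H](O)c1ccco1 | intermediate
3 | 6-oxoheptanoic acid | CC(=O)CCCCC(=O)O | starting material
4 | methyl 6-oxoheptanoate | COC(=O)CCCCC(C)=O | intermediate
5 | methyl 5,7-dibromo-6-oxoheptanoate (racemic) | COC(=O)CCCC(Br)C(=O)CBr | intermediate
6 | ethylzinc-bound oxyallyl cation from 5 (bromide) | COC(=O)CCC[CH+]C(=C)O[Zn]CC.[Br-] | intermediate (not isolated)
7 | C5-axial epimer of cycloadduct 8 | N#CC[C@H](O)[C@@]12C=C[C@@H](O1)[C@@H](CCCC(=O)OC)C(=O)C2 | intermediate (not isolated)
8 | cycloadduct: 8-oxabicyclo[3.2.1]oct-6-en-3-one (ketone C14) with the (S)-CH(OH)CH2CN arm on bridgehead C12 and the equatorial (CH2)3CO2Me chain on C5; C12 and C6 as in the target | N#CC[C@H](O)[C@@]12C=C[C@@H](O1)[C@H](CCCC(=O)OC)C(=O)C2 | intermediate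
9 | C11 tert-butyldimethylsilyl ether of 8 | N#CC[C@H](O[Si](C)(C)C(C)(C)C)[C@@]12C=C[C@@H](O1)[C@H](CCCC(=O)OC)C(=O)C2 | intermediate
10 | bridged lactone from 9 (3,9-dioxabicyclo[4.2.1]non-7-en-4-one; ring oxygen on C5 with retention) | N#CC[C@H](O[Si](C)(C)C(C)(C)C)[C@@]12C=C[C@@H](O1)[C@H](CCCC(=O)OC)OC(=O)C2 | intermediate
11 | lactol from 10 (C14 hemiacetal, both anomers) | N#CC[C@H](O[Si](C)(C)C(C)(C)C)[C@@]12C=C[C@@H](O1)[C@H](CCCC(=O)OC)OC(O)C2 | intermediate
12 | hexyltriphenylphosphonium bromide | CCCCCC[P+](c1ccccc1)(c1ccccc1)c1ccccc1.[Br-] | starting material
13 | hydroxy ester: 2,5-dihydrofuran (C7=C8) with (Z)-oct-2-enyl (β) and CH(OTBS)CH2CN (α) on C12 and CH(OH)(CH2)3CO2Me (β) on C6; C5 opposite to the target | CCCCC/C=C\C[C@@]1([C@@H](O[Si](C)(C)C(C)(C)C)CC#N)O[C@@H]([C@H](CCCC(=O)OC)O)C=C1 | intermediate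
14 | β-epoxide of 13 at C7–C8 (oxygen cis to C5 and C13) | CCCCC/C=C\C[C@@]1([C@@H](O[Si](C)(C)C(C)(C)C)CC#N)O[C@@H]([C@H](CCCC(=O)OC)O)[C@H]2O[C@@H]12 | intermediate
15 | epoxy acetate: C5 acetate in the configuration of the target, β-epoxide retained | CCCCC/C=C\C[C@@]1([C@@H](O[Si](C)(C)C(C)(C)C)CC#N)O[C@@H]([C@@H](CCCC(=O)OC)OC(C)=O)[C@H]2O[C@@H]12 | intermediate
16 | cyclic ketimine (cis-fused bicycle, C9=NH, C7 hydroxyl β) | CCCCC/C=C\C[C@]12[C@@H](O[Si](C)(C)C(C)(C)C)CC(=N)[C@H]1[C@H](O)[C@H]([C@@H](CCCC(=O)OC)OC(C)=O)O2 | intermediate (not isolated)
17 | hydroxy ketone: ring A cyclopentanone cis-fused to ring B; C7 hydroxyl β; C11 silyl ether; C5 acetate | CCCCC/C=C\C[C@]12[C@@H](O[Si](C)(C)C(C)(C)C)CC(=O)[C@H]1[C@H](O)[C@H]([C@@H](CCCC(=O)OC)OC(C)=O)O2 | intermediate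
18 | C7 triethylsilyl ether of 17 | CCCCC/C=C\C[C@]12[C@@H](O[Si](C)(C)C(C)(C)C)CC(=O)[C@H]1[C@H](O[Si](CC)(CC)CC)[C@H]([C@@H](CCCC(=O)OC)OC(C)=O)O2 | intermediate
19 | C10-chloro derivative of 18 (C10 epimers) | CCCCC/C=C\C[C@]12[C@@H](O[Si](C)(C)C(C)(C)C)C(Cl)C(=O)[C@H]1[C@H](O[Si](CC)(CC)CC)[C@H]([C@@H](CCCC(=O)OC)OC(C)=O)O2 | intermediate
20 | chloro diol ketone (free C7 and C11 hydroxyls, C5 acetate) | CCCCC/C=C\C[C@]12[C@@H](O)C(Cl)C(=O)[C@H]1[C@H](O)[C@H]([C@@H](CCCC(=O)OC)OC(C)=O)O2 | intermediate
21 | triacetate (C5, C7 and C11 acetates) of the chloro ketone | CCCCC/C=C\C[C@]12[C@@H](OC(C)=O)C(Cl)C(=O)[C@H]1[C@H](OC(C)=O)[C@H]([C@@H](CCCC(=O)OC)OC(C)=O)O2 | intermediate (not isolated)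
22 | CNP0318775.1: methyl ester of the 5,7-diacetoxy-10-chloro-9-oxo-6,12-epoxyprosta-10,14(Z)-dienoic acid, configured as in the SMILES | CCCCC/C=C\C[C@]12C=C(Cl)C(=O)[C@H]1[C@H](OC(C)=O)[C@H]([C@@H](CCCC(=O)OC)OC(C)=O)O2 | target

## Step count and least certain steps

Total: 15 steps. Longest linear sequence: 14 steps (3 to 22 through steps 2–15); the branch from 1 (step 1) joins at step 4.

**Step 4 (key step).** Three processes may interfere: reduction of the dibromide without capture by the furan, because the mono-alkylated oxyallyl is less stabilised than the dialkyl cations on which the method usually runs; weak or reversed facial guidance by the zinc alkoxide; and ionisation of the furyl carbinol at the Lewis-acidic zinc. The fallback gives up chelation and relies on separation. It sets out from 2, which is silylated (t-BuMe2SiOTf, 2,6-lutidine) to the silyl ether F1. F1 is combined with 5 and zinc–copper couple under ultrasound in THF, followed by DBU equilibration at C5. The two cycloadducts differ in ring configuration relative to the fixed C11 centre, so they are diastereomers and are separated by chromatography. The required one is 9, where the route is rejoined.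

**Step 11.** The wrong epoxide C–O bond may break (radical at C7), since the two carbons are electronically alike. The C8 radical may also be reduced by a second trivalent titanium before it adds to the nitrile, which leads to deoxygenation. The fallback fixes the regiochemistry through the neighbouring C5 acetate and sets out from 13.
- Mitsunobu reaction of 13 (PPh3, DIAD, AcOH) gives the inverted alkene acetate F2.
- NIS in dry CH2Cl2, then water: the C5 acetate carbonyl attacks C7 from the β face through a six-membered acetoxonium ion while iodine occupies C8 on the α face. The reversible iodonium of the (Z)-alkene has no internal nucleophile. Hydrolysis gives the iodo hydroxy acetate F3.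
- (Me3Si)3SiH and AIBN (benzene, 80 °C, slow addition), then dilute aqueous acid: the C8 radical cyclises 5-exo onto the nitrile and the route is rejoined at 17.
- Any acetyl migration between the C5 and C7 oxygens is without consequence, because all free hydroxyls are acetylated in step 15.

**Step 7.** Competing reduction of the C1 methyl ester or the nitrile, or over-reduction past the lactol, may occur. The fallback keeps C1 as a spectator carboxylate and sets out from 9.
- LiOH (THF–H2O, 0 °C) gives the keto acid F4.
- The same silyl peroxide oxidation, after silylation of the acid in situ, gives the lactone acid F5.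
- i-Bu2AlH (2.2 equiv, −78 °C; the aluminium carboxylate is not reduced) gives the lactol acid F6.
- Olefination with 3.5 equiv of the ylide from 12 gives the hydroxy acid F7, whose carboxylate cannot be attacked by the C5 alkoxide.
- Acidification to pH 5 at 0 °C and Me3SiCHN2 (MeOH–toluene) rejoin the route at 13.

**Step 8.** The C5 alkoxide may transesterify onto the C1 ester (δ-lactonisation) during the olefination, and Z-selectivity may erode. The fallback sets out from 11 and lets the olefination mixture warm until lactonisation is complete, so that the δ-lactone F8 is isolated as a single compound. NaOMe (cat.) in MeOH at 0 °C, quenched with AcOH at 0 °C, reopens it to 13, which is used at once.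

**Step 10.** Substitution at the hindered α-alkoxy carbinol may be slow, and elimination or participation of the C1 ester carbonyl may compete. The fallback replaces the redox condensation by sulfonate displacement. It sets out from 14: MsCl and Et3N give the mesylate F9, and CsOAc with 18-crown-6 (toluene, 80 °C) displaces it with inversion to rejoin the route at 15.

## Further compounds

F1 | step 4 | (S)-3-(tert-butyldimethylsilyloxy)-3-(furan-2-yl)propanenitrile | N#CC[C@H](O[Si](C)(C)C(C)(C)C)c1ccco1
F2 | step 11 | C5 acetate (target configuration) of the 2,5-dihydrofuran 13 skeleton, C7=C8 intact | CCCCC/C=C\C[C@@]1([C@@H](O[Si](C)(C)C(C)(C)C)CC#N)O[C@@H]([C@@H](CCCC(=O)OC)OC(C)=O)C=C1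
F3 | step 11 | iodo hydroxy acetate: iodine on C8 (α), hydroxyl on C7 (β), C5 acetate | CCCCC/C=C\C[C@@]1([C@@H](O[Si](C)(C)C(C)(C)C)CC#N)O[C@@H]([C@@H](CCCC(=O)OC)OC(C)=O)[C@@H](O)[C@@H]1I
F4 | step 7 | keto acid: C1 carboxylic acid corresponding to 9 | N#CC[C@H](O[Si](C)(C)C(C)(C)C)[C@@]12C=C[C@@H](O1)[C@H](CCCC(=O)O)C(=O)C2
F5 | step 7 | lactone acid: C1 carboxylic acid corresponding to 10 | N#CC[C@H](O[Si](C)(C)C(C)(C)C)[C@@]12C=C[C@@H](O1)[C@H](CCCC(=O)O)OC(=O)C2
F6 | step 7 | lactol acid: C1 carboxylic acid corresponding to 11 | N#CC[C@H](O[Si](C)(C)C(C)(C)C)[C@@]12C=C[C@@H](O1)[C@H](CCCC(=O)O)OC(O)C2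
F7 | step 7 | hydroxy acid: C1 carboxylic acid corresponding to 13 | CCCCC/C=C\C[C@@]1([C@@H](O[Si](C)(C)C(C)(C)C)CC#N)O[C@@H]([C@H](CCCC(=O)O)O)C=C1
F8 | step 8 | δ-lactone between the C5 oxygen and C1 of 13 | CCCCC/C=C\C[C@@]1([C@@H](O[Si](C)(C)C(C)(C)C)CC#N)O[C@@H]([C@@H]2CCCC(=O)O2)C=C1
F9 | step 10 | C5 methanesulfonate of epoxy alcohol 14 | CCCCC/C=C\C[C@@]1([C@@H](O[Si](C)(C)C(C)(C)C)CC#N)O[C@@H]([C@H](CCCC(=O)OC)OS(C)(=O)=O)[C@H]2O[C@@H]12
A1 | alternative 1 | bicyclic enone with trimethylsilyl on C10 in place of chlorine | CCCCC/C=C\C[C@]12C=C([Si](C)(C)C)C(=O)[C@H]1[C@H](OC(C)=O)[C@H]([C@@H](CCCC(=O)OC)OC(C)=O)O2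
A2 | alternative 1 | 4-alkynal: ring B with the C9 aldehyde on C8 and the trimethylsilylethynyl group on C12 | CCCCC/C=C\C[C@]1(C#C[Si](C)(C)C)[C@@H](C=O)[C@H](OC(C)=O)[C@H]([C@@H](CCCC(=O)OC)OC(C)=O)O1
A3 | alternative 2 | cis-fused bicycle with C7 hydroxyl and C6 vinyl group cis, C9 silyl ether | CCCCC/C=C\C[C@]12C=C(Cl)C(O[Si](C)(C)C(C)(C)C)[C@H]1[C@H](O)[C@H](C=C)O2
A4 | alternative 2 | ring A aldehyde with the (Z)-γ-alkoxyallyl tributylstannane on the C12 oxygen | CCCCC/C=C\C[C@]1(O/C=C\C[Sn](CCCC)(CCCC)CCCC)C=C(Cl)C(O[Si](C)(C)C(C)(C)C)[C@H]1C=O
A5 | alternative 3 | tetrahydrofuran-3-one with quaternary C12, C8 ester and C7 ketone | CCCCC/C=C\C[C@]1(COCc2ccc(OC)cc2)C(C(=O)OCC[Si](C)(C)C)C(=O)[C@H]([C@@H](CCCC(=O)OC)O[Si](C)(C)C(C)(C)C)O1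
A6 | alternative 3 | acyclic diazo keto ester with the C12–H ether | CCCCC/C=C\C[C@@H](COCc1ccc(OC)cc1)O[C@@H]([C@@H](CCCC(=O)OC)O[Si](C)(C)C(C)(C)C)C(=O)C(=[N+]=[N-])C(=O)OCC[Si](C)(C)C
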